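## Retrosynthetic overview

1. Feature: on ring A (C1–C5, C10; labdane numbering) the 2β-oxygen and the C10 methyl C20 are 1,3-syn-diaxial. C20 is therefore handed from a C2 hydroxyl to C10 across a C1=C10 alkene as a cyclopropane CH2, and the surplus C1–C20 bond is cut afterwards through the C2 ketone.
2. Endgame disconnections: C2 acetate; C13=C14 (Z) by syn-carbocupration of a C13≡C14 ynoate; C8=C17 by methylenation of a C8 ketone; C9–C11 by Negishi coupling of the C8=C9 enol triflate of the C9 ketone.
3. Core: 2β-OH by α-face hydride on the C2 ketone; 5α-H by hydrogenation of C5=C6 under the 10β-methyl; 10β-methyl by Li/NH3 opening of the cyclopropyl ketone; cyclopropane by hydroxyl-directed Simmons–Smith reaction of the (R)-dienol, itself from CBS reduction of an achiral dienone.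
4. Ring order: ring A is dimedone; ring B (C5–C10) is closed by vinylogous aldol condensation (C5=C6) after Stork–Danheiser union (C9–C10) with a dithiane C9 unit carrying C6–C8; the cyclopropane (C1, C10, C20) is a third, temporary ring (made in step 7, opened in step 9).

Key step: step 7

Remark on numbering: all bicyclic compounds are described with labdane numbering (ring A = C1–C5, C10; ring B = C5–C10; C20 = carbon on C10); β is the face that carries C20.
Remark on the target: the SMILES is read as the normal-series labdane (2R,5S,9S,10S), i.e. 10β-CH3, 5α-H, 9α-H (β side chain), 2β-OAc, 13Z.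
Remark on step order: the cyclopropane is opened before C5=C6 is hydrogenated, so that the hydrogenation runs on a 4,4,10-trimethyl-Δ5-octalin and no vinylcyclopropane is exposed to a hydrogenation catalyst.

## Route

Step 1
Reactants: 1 dimedone
Product: 2 3-ethoxy-5,5-dimethylcyclohex-2-en-1-one
Conditions: EtOH, TsOH·H2O (cat.), toluene, reflux, Dean–Stark
Reagents that add atoms: ethanol, CCO
Why: Acid-catalysed enol etherification of the symmetrical 1,3-diketone (vinylogous ester formation) is driven by azeotropic removal of water and creates no stereocentre.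

Step 2
Reactants: 3 1,3-dithiane; 4 2-(2-bromoethyl)-1,3-dioxolane
Product: 6 2-[2-(1,3-dioxolan-2-yl)ethyl]-1,3-dithiane, via 2-lithio-1,3-dithiane 5 (not isolated)
Conditions: n-BuLi, THF, −30 °C; then 4, −78 → 0 °C
Reagents that add atoms: none
Why: Corey–Seebach alkylation, in which the dithiane anion displaces the primary bromide by SN2, attaches C6–C8 (C6 as masked aldehyde) to the masked acyl carbon C9.

Step 3
Reactants: 6 2-[2-(1,3-dioxolan-2-yl)ethyl]-1,3-dithiane; 2 3-ethoxy-5,5-dimethylcyclohex-2-en-1-one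
Product: 9 3-{2-[2-(1,3-dioxolan-2-yl)ethyl]-1,3-dithian-2-yl}-5,5-dimethylcyclohex-2-en-1-one, via lithiated dithiane 7 (not isolated), via tertiary carbinol adduct 8 (not isolated)
Conditions: n-BuLi, THF, −25 °C, 2 h; then 2, −78 → 0 °C; then 1 M HCl, THF, 0 °C, short contact
Reagents that add atoms: water, O
Why: Stork–Danheiser sequence (1,2-addition to the vinylogous ester carbonyl, then acid-induced transposition with loss of ethanol) forms C9–C10, and because ring A is symmetrical a competing 1,4-addition–elimination would converge on the same enone.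

Step 4
Reactants: 9 3-{2-[2-(1,3-dioxolan-2-yl)ethyl]-1,3-dithian-2-yl}-5,5-dimethylcyclohex-2-en-1-one
Product: 12 dithiane dienone (C2 ketone; C1=C10; C5=C6; C9 1,3-dithiane; 4,4-dimethyl), via keto aldehyde 10 (not isolated), via vinylogous aldol adduct 11 (not isolated)
Conditions: TsOH·H2O (0.3 equiv), THF/H2O, 60 °C; then toluene, reflux, Dean–Stark
Reagents that add atoms: none
Why: Acid unmasks the C6 aldehyde and the neutral dienol (O–C2=C1–C10=C5) attacks it through its γ-terminus C5, the position of largest HOMO coefficient in a neutral dienol, in an intramolecular vinylogous aldol reaction (6-(enolendo)-exo-trig) whose dehydration to the linear, fully conjugated dienone is the thermodynamic sink.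

Step 5
Reactants: 12 dithiane dienone
Product: 13 dioxolane dienone (C2 ketone; C1=C10; C5=C6; C9 dioxolane; 4,4-dimethyl)
Conditions: PhI(OCOCF3)2, ethylene glycol, MeCN, rt
Reagents that add atoms: ethylene glycol, OCCO
Why: Hypervalent-iodine oxidative dethioacetalisation in the presence of the diol traps the sulfonium-activated C9 directly as the dioxolane, which removes sulfur before the zinc carbenoid, dissolving-metal and hydrogenation steps.

Step 6
Reactants: 13 dioxolane dienone
Product: 14 (R)-dienol (2β-OH; C1=C10; C5=C6; C9 dioxolane)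
Conditions: (S)-2-methyl-CBS-oxazaborolidine (15 mol %), catecholborane, toluene, −78 °C; aqueous NaOH wash
Reagents that add atoms: none
Why: Corey–Bakshi–Shibata reduction, in which the (S)-oxazaborolidine binds the carbonyl with the unsaturated C1=C10 flank as the large group and delivers hydride to one face, should give the (R)-carbinol as the only stereocentre of an otherwise achiral molecule.

Step 7
Reactants: 14 (R)-dienol
Product: 16 cyclopropyl carbinol (2β-OH; CH2 C20 bridging C1 and C10 on the β-face; C5=C6; C9 dioxolane), via iodomethylzinc alkoxide 15 (not isolated)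
Conditions: Zn(CH2I)2 pre-formed from Et2Zn (2.2 equiv) and CH2I2 (4.4 equiv), CH2Cl2, 0 °C; add 14, −10 → 0 °C; quench with aqueous NaHCO3/NH4Cl
Reagents that add atoms: diiodomethane, ICI
Why: Bis(iodomethyl)zinc is protonated by the C2 hydroxyl to give the iodomethylzinc alkoxide 15, and a zinc carbenoid held at that alkoxide transfers CH2 to the adjacent C1=C10 bond through the concerted butterfly transition state of the Simmons–Smith reaction, so C10–C20 and C1–C20 form stereospecifically on one face. The closest known reaction type is the hydroxyl-directed Simmons–Smith (Furukawa) cyclopropanation of cyclohex-2-en-1-ols, which gives syn-cyclopropyl carbinols, and of dienols, which react at the alkene proximal to the hydroxyl. The three-membered ring C1–C10–C20 is closed by this concerted [2+1] methylene transfer, not by a stepwise ring closure. The new stereocentres C1 and C10 are both controlled by the C2 carbinol, whose β-oxygen delivers C20 to the β-face and so fixes the quaternary C10 in the absolute sense set in step 6. The step needs site selectivity for C1=C10 over C5=C6 and β-facial selectivity; both should be secured by alkoxide coordination, helped by C5=C6 being remote from oxygen, trisubstituted and flanked by the quaternary C4 and C10.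

Step 8
Reactants: 16 cyclopropyl carbinol
Product: 17 cyclopropyl ketone (C2 ketone; β-cyclopropane C1–C10–C20; C5=C6; C9 dioxolane)
Conditions: Dess–Martin periodinane, NaHCO3, CH2Cl2, 0 °C → rt
Reagents that add atoms: none
Why: Buffered Dess–Martin oxidation converts the carbinol to the ketone without ionising the acid-labile cyclopropylcarbinyl system, and C1 and C10 are untouched.

Step 9
Reactants: 17 cyclopropyl ketone
Product: 19 10β-methyl Δ5 ketone (C2 ketone; C5=C6; C9 dioxolane), via lithium enolate 18 (not isolated)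
Conditions: Li (2.5 equiv), NH3(l)/THF, −78 °C; isoprene, then solid NH4Cl
Reagents that add atoms: none
Why: In the dissolving-metal reduction of a cyclopropyl ketone the ketyl cleaves the bond that overlaps best with the carbonyl π system, here the exocyclic C1–C20 bond (the ring bond C1–C10 lies near the nodal planes of both the C=O and the C5=C6 π systems), which leaves C20 as the methyl on C10 with its configuration retained.

Step 10
Reactants: 19 10β-methyl Δ5 ketone
Product: 20 trans-decalin ketone (C2 ketone; 5α-H; 10β-methyl; C9 dioxolane)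
Conditions: H2 (3 atm), 10 % Pd/C, EtOAc, rt
Reagents that add atoms: none
Why: Heterogeneous hydrogenation of a 4,4,10-trimethyl-Δ5-octalin should add hydrogen to C5 from the α-face because the axial 10β-methyl shields the β-face, which gives the trans ring fusion.

Step 11
Reactants: 20 trans-decalin ketone
Product: 22 2β-hydroxy-9-ketone (5α-H; 10β-methyl), via hydroxy ketal 21 (not isolated)
Conditions: L-Selectride, THF, −78 °C; NaOH, H2O2, 0 °C; then 2 M HCl, THF, rt
Reagents that add atoms: water, O
Why: The bulky hydride should approach C2 along the equatorial α-trajectory because the axial β-trajectory is blocked by the syn-axial methyls on C4 and C10, giving the axial 2β-alcohol, and the acidic work-up then hydrolyses the C9 dioxolane.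

Step 12
Reactants: 22 2β-hydroxy-9-ketone
Product: 23 2β-TBS ether of the 9-ketone
Conditions: TBSOTf, 2,6-lutidine, CH2Cl2, −78 → 0 °C
Reagents that add atoms: tert-butyldimethylsilyl trifluoromethanesulfonate, CC(C)(C)[Si](C)(C)OS(=O)(=O)C(F)(F)F
Why: Silylation with the silyl triflate protects the hindered axial alcohol as an ether that withstands the strong bases, borane, oxidants and ylide used later.

Step 13
Reactants: 23 2β-TBS ether of the 9-ketone
Product: 25 C8=C9 enol triflate (2β-OTBS), via potassium enolate 24 (not isolated)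
Conditions: KHMDS, THF, −78 °C; PhNTf2, −78 → 0 °C
Reagents that add atoms: N-phenylbis(trifluoromethanesulfonimide), O=S(=O)(N(c1ccccc1)S(=O)(=O)C(F)(F)F)C(F)(F)F
Why: Enolisation is regiospecific because C8 is the only enolisable α-carbon (C10 is quaternary), and O-triflation of the enolate gives the vinyl triflate.

Step 14
Reactants: 25 C8=C9 enol triflate; 4 2-(2-bromoethyl)-1,3-dioxolane
Product: 27 C8=C9 alkene with CH2CH2-(1,3-dioxolan-2-yl) on C9 (2β-OTBS), via alkylzinc bromide 26 (not isolated)
Conditions: 4, Zn dust, LiCl, THF, 40 °C; then 25, Pd(OAc)2 (5 mol %), SPhos (10 mol %), THF/NMP, 50 °C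
Reagents that add atoms: none
Why: Negishi cross-coupling (oxidative addition of Pd(0) into the vinyl triflate, transmetalation with the primary alkylzinc bromide, reductive elimination) forms C9–C11 and brings in C11–C13 with C13 as masked aldehyde.

Step 15
Reactants: 27 C8=C9 alkene
Product: 29 8α-alcohol (9α-H; β side chain on C9; 2β-OTBS), via alkylborane 28 (not isolated)
Conditions: BH3·THF, THF, 0 °C → rt; then NaOH, H2O2, 0 °C → rt
Reagents that add atoms: hydrogen peroxide, OO
Why: Hydroboration–oxidation adds B–H syn to the trisubstituted alkene from the α-face (anti to the axial 10β-methyl) with boron on the less substituted C8, which sets 9α-H and 8α-OH, and the C–B bond is oxidised with retention.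

Step 16
Reactants: 29 8α-alcohol
Product: 30 C8 ketone (9α-H; 2β-OTBS)
Conditions: Dess–Martin periodinane, NaHCO3, CH2Cl2, rt
Reagents that add atoms: none
Why: Dess–Martin oxidation gives the C8 ketone, and the now epimerisable C9 already holds its thermodynamically favoured equatorial β side chain.

Step 17
Reactants: 30 C8 ketone
Product: 31 8(17)-methylene acetal (C13 as dioxolane; 2β-OTBS)
Conditions: Ph3PCH3Br, KOtBu, toluene, 80 °C
Reagents that add atoms: methyltriphenylphosphonium bromide, C[P+](c1ccccc1)(c1ccccc1)c1ccccc1.[Br-]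
Why: Wittig methylenation of the hindered ketone installs the exocyclic C8=C17 alkene, and any base-mediated equilibration at C9 before olefination favours the desired equatorial side chain.

Step 18
Reactants: 31 8(17)-methylene acetal
Product: 32 C13 aldehyde (14,15,16-trinorlabd-8(17)-en-13-al; 2β-OTBS)
Conditions: PPTS (cat.), acetone/H2O (10:1), 55 °C
Reagents that add atoms: water, O
Why: Mild buffered acetal hydrolysis frees the aldehyde while the hindered TBS ether survives, and the weak acid is chosen to avoid Prins-type attack of the exocyclic alkene on the aldehyde.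

Step 19
Reactants: 32 C13 aldehyde
Product: 33 14,14-dibromo-13-ene (C13H=CBr2; 2β-OTBS)
Conditions: CBr4, PPh3, Et3N, CH2Cl2, 0 °C
Reagents that add atoms: carbon tetrabromide, BrC(Br)(Br)Br
Why: Ramirez–Corey–Fuchs dibromo-olefination with the ylide Ph3P=CBr2 adds C14 to the aldehyde.

Step 20
Reactants: 33 14,14-dibromo-13-ene
Product: 35 methyl 13-yn-15-oate (C13≡C14–CO2Me; 2β-OTBS), via lithium acetylide 34 (not isolated)
Conditions: n-BuLi (2.2 equiv), THF, −78 → −20 °C; then ClCO2Me, −78 °C
Reagents that add atoms: methyl chloroformate, COC(Cl)=O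
Why: In the second Corey–Fuchs stage, bromine–lithium exchange, α-elimination and 1,2-hydride shift give the lithium acetylide, which is C-acylated by the chloroformate to the 2-alkynoate.

Step 21
Reactants: 35 methyl 13-yn-15-oate
Product: 37 methyl (13Z)-2β-(TBS-oxy)labda-8(17),13-dien-15-oate, via alkenylcuprate 36 (not isolated)
Conditions: Me2CuLi (from CuI and 2 MeLi), THF, −78 °C; MeOH then aqueous NH4Cl at −78 °C
Reagents that add atoms: lithium dimethylcuprate, [Li+].C[Cu-]C
Why: syn-Carbocupration of the alkynoate places the methyl C16 and copper cis across C13=C14, and protonation at low temperature with retention leaves C12 cis to the ester, i.e. the 13Z trisubstituted enoate.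

Step 22
Reactants: 37 methyl (13Z)-2β-(TBS-oxy)labda-8(17),13-dien-15-oate
Product: 38 methyl (13Z)-2β-hydroxylabda-8(17),13-dien-15-oate
Conditions: HF·pyridine, THF, 0 °C → rt
Reagents that add atoms: none
Why: Fluoride-mediated desilylation frees the 2β-alcohol under conditions too weakly acidic to move the exocyclic alkene or the Z-alkene.

Step 23
Reactants: 38 methyl (13Z)-2β-hydroxylabda-8(17),13-dien-15-oate
Product: 39 (13Z)-2β-hydroxylabda-8(17),13-dien-15-oic acid
Conditions: LiOH, THF/MeOH/H2O, 45 °C; then 1 M HCl to pH 3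
Reagents that add atoms: lithium hydroxide, [Li+].[OH-]
Why: Saponification (BAc2) of the methyl ester under mild conditions should give the acid without Z/E equilibration through the dienolate.

Step 24
Reactants: 39 (13Z)-2β-hydroxylabda-8(17),13-dien-15-oic acid
Product: 41 (13Z)-2β-acetoxylabda-8(17),13-dien-15-oic acid, via mixed anhydride 40 (not isolated)
Conditions: Ac2O, pyridine, DMAP (cat.), CH2Cl2, rt; then H2O/THF, rt
Reagents that add atoms: acetic anhydride, CC(=O)OC(C)=O
Why: DMAP-catalysed acetylation esterifies the hindered axial 2β-alcohol, and the transient C15 mixed anhydride is cleaved by water at its less hindered, non-conjugated acetyl carbonyl during work-up, returning the free acid.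

## Compound list

1 | dimedone (5,5-dimethylcyclohexane-1,3-dione) | CC1(C)CC(=O)CC(=O)C1 | starting material
2 | 3-ethoxy-5,5-dimethylcyclohex-2-en-1-one | CCOC1=CC(=O)CC(C)(C)C1 | intermediate
3 | 1,3-dithiane | C1CSCSC1 | starting material
4 | 2-(2-bromoethyl)-1,3-dioxolane | BrCCC1OCCO1 | starting material
5 | 2-lithio-1,3-dithiane | [Li]C1SCCCS1 | intermediate
6 | 2-[2-(1,3-dioxolan-2-yl)ethyl]-1,3-dithiane | C1CSC(CCC2OCCO2)SC1 | intermediate
7 | 2-lithio-2-[2-(1,3-dioxolan-2-yl)ethyl]-1,3-dithiane | [Li]C1(CCC2OCCO2)SCCCS1 | intermediate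
8 | 1-{2-[2-(1,3-dioxolan-2-yl)ethyl]-1,3-dithian-2-yl}-3-ethoxy-5,5-dimethylcyclohex-2-en-1-ol (racemic) | CCOC1=CC(O)(C2(CCC3OCCO3)SCCCS2)CC(C)(C)C1 | intermediate
9 | 3-{2-[2-(1,3-dioxolan-2-yl)ethyl]-1,3-dithian-2-yl}-5,5-dimethylcyclohex-2-en-1-one | O=C1C=C(C2(CCC3OCCO3)SCCCS2)CC(C)(C)C1 | intermediate
10 | 3-[2-(5,5-dimethyl-3-oxocyclohex-1-en-1-yl)-1,3-dithian-2-yl]propanal | O=CCCC1(C2=CC(=O)CC(C)(C)C2)SCCCS1 | intermediate
11 | vinylogous aldol adduct (C2 ketone, C1=C10, C6 hydroxyl, C9 dithiane; diastereomer mixture) | O=C1C=C2C(C(O)CCC23SCCCS3)C(C)(C)C1 | intermediate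
12 | 5',5'-dimethyl-2',3',5',6'-tetrahydro-7'H-spiro[1,3-dithiane-2,1'-naphthalen]-7'-one (C2 ketone, C1=C10, C5=C6, C9 dithiane) | O=C1C=C2C(=CCCC23SCCCS3)C(C)(C)C1 | intermediate
13 | 5',5'-dimethyl-2',3',5',6'-tetrahydro-7'H-spiro[1,3-dioxolane-2,1'-naphthalen]-7'-one (C9 dioxolane dienone) | O=C1C=C2C(=CCCC23OCCO3)C(C)(C)C1 | intermediate
14 | (R)-dienol: 2β-hydroxy, C1=C10, C5=C6, 4,4-dimethyl, C9 dioxolane | O[C@H]1C=C2C(=CCCC23OCCO3)C(C)(C)C1 | intermediate
15 | iodomethylzinc alkoxide of 14 | IC[Zn]O[C@H]1C=C2C(=CCCC23OCCO3)C(C)(C)C1 | intermediate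
16 | cyclopropyl carbinol: 2β-OH, cyclopropane C1–C10–C20 on the β-face, C5=C6, C9 dioxolane | O[C@H]1[C@H]2C[C@@]23C(=CCCC34OCCO4)C(C)(C)C1 | intermediate
17 | cyclopropyl ketone: C2 ketone, β-cyclopropane C1–C10–C20, C5=C6, C9 dioxolane | O=C1[C@H]2C[C@@]23C(=CCCC34OCCO4)C(C)(C)C1 | intermediate
18 | lithium C1=C2 enolate of 19 | [Li]OC1=C[C@@]2(C)C(=CCCC23OCCO3)C(C)(C)C1 | intermediate
19 | 10β-methyl Δ5 ketone: C2 ketone, C5=C6, 4,4,10-trimethyl, C9 dioxolane | O=C1C[C@@]2(C)C(=CCCC23OCCO3)C(C)(C)C1 | intermediate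
20 | trans-decalin ketone: C2 ketone, 5α-H, 10β-methyl, C9 dioxolane | O=C1C[C@@]2(C)[C@@H](CCCC23OCCO3)C(C)(C)C1 | intermediate
21 | 2β-hydroxy C9 dioxolane (5α-H, 10β-methyl) | O[C@H]1C[C@@]2(C)[C@@H](CCCC23OCCO3)C(C)(C)C1 | intermediate
22 | 2β-hydroxy-9-ketone (5α-H, 10β-methyl, 4,4-dimethyl) | O[C@H]1C[C@@]2(C)[C@@H](CCCC2=O)C(C)(C)C1 | intermediate
23 | 2β-(tert-butyldimethylsilyloxy)-9-ketone | CC(C)(C)[Si](C)(C)O[C@H]1C[C@@]2(C)[C@@H](CCCC2=O)C(C)(C)C1 | intermediate
24 | potassium C8=C9 enolate of 23 | CC(C)(C)[Si](C)(C)O[C@H]1C[C@@]2(C)[C@@H](CCC=C2O[K])C(C)(C)C1 | intermediate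
25 | C8=C9 enol triflate (triflate on C9; 2β-OTBS) | CC(C)(C)[Si](C)(C)O[C@H]1C[C@@]2(C)[C@@H](CCC=C2OS(=O)(=O)C(F)(F)F)C(C)(C)C1 | intermediate
26 | [2-(1,3-dioxolan-2-yl)ethyl]zinc bromide | Br[Zn]CCC1OCCO1 | intermediate
27 | C8=C9 alkene with 2-(1,3-dioxolan-2-yl)ethyl on C9 (2β-OTBS) | CC(C)(C)[Si](C)(C)O[C@H]1C[C@@]2(C)[C@@H](CCC=C2CCC3OCCO3)C(C)(C)C1 | intermediate
28 | 8α-boryl compound (9α-H) | CC(C)(C)[Si](C)(C)O[C@H]1C[C@@]2(C)[C@@H](CC[C@@H](B)[C@@H]2CCC3OCCO3)C(C)(C)C1 | intermediate
29 | 8α-alcohol (9α-H, β side chain on C9, 2β-OTBS) | CC(C)(C)[Si](C)(C)O[C@H]1C[C@@]2(C)[C@@H](CC[C@@H](O)[C@@H]2CCC3OCCO3)C(C)(C)C1 | intermediate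
30 | C8 ketone (9α-H, 2β-OTBS, C13 as dioxolane) | CC(C)(C)[Si](C)(C)O[C@H]1C[C@@]2(C)[C@@H](CCC(=O)[C@@H]2CCC3OCCO3)C(C)(C)C1 | intermediate
31 | 8(17)-methylene compound, C13 as dioxolane (2β-OTBS) | CC(C)(C)[Si](C)(C)O[C@H]1C[C@@]2(C)[C@@H](CCC(=C)[C@@H]2CCC3OCCO3)C(C)(C)C1 | intermediate
32 | 2β-(TBS-oxy)-14,15,16-trinorlabd-8(17)-en-13-al | CC(C)(C)[Si](C)(C)O[C@H]1C[C@@]2(C)[C@@H](CCC(=C)[C@@H]2CCC=O)C(C)(C)C1 | intermediate
33 | 14,14-dibromo-13-ene (C13H=CBr2; 8(17)-ene; 2β-OTBS) | CC(C)(C)[Si](C)(C)O[C@H]1C[C@@]2(C)[C@@H](CCC(=C)[C@@H]2CCC=C(Br)Br)C(C)(C)C1 | intermediate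
34 | lithium acetylide (C13≡C14–Li) | CC(C)(C)[Si](C)(C)O[C@H]1C[C@@]2(C)[C@@H](CCC(=C)[C@@H]2CCC#C[Li])C(C)(C)C1 | intermediate
35 | methyl 2β-(TBS-oxy)-16-norlabd-8(17)-en-13-yn-15-oate | CC(C)(C)[Si](C)(C)O[C@H]1C[C@@]2(C)[C@@H](CCC(=C)[C@@H]2CCC#CC(=O)OC)C(C)(C)C1 | intermediate
36 | lithium alkenyl(methyl)cuprate (Cu on C14 cis to C16) | CC(C)(C)[Si](C)(C)O[C@H]1C[C@@]2(C)[C@@H](CCC(=C)[C@@H]2CC/C(C)=C(/[Cu-]C)C(=O)OC)C(C)(C)C1.[Li+] | intermediate
37 | methyl (13Z)-2β-(tert-butyldimethylsilyloxy)labda-8(17),13-dien-15-oate | CC(C)(C)[Si](C)(C)O[C@H]1C[C@@]2(C)[C@@H](CCC(=C)[C@@H]2CC/C(C)=C\C(=O)OC)C(C)(C)C1 | intermediate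
38 | methyl (13Z)-2β-hydroxylabda-8(17),13-dien-15-oate | O[C@H]1C[C@@]2(C)[C@@H](CCC(=C)[C@@H]2CC/C(C)=C\C(=O)OC)C(C)(C)C1 | intermediate
39 | (13Z)-2β-hydroxylabda-8(17),13-dien-15-oic acid | O[C@H]1C[C@@]2(C)[C@@H](CCC(=C)[C@@H]2CC/C(C)=C\C(=O)O)C(C)(C)C1 | intermediate
40 | C15 acetic mixed anhydride of the 2β-acetate | CC(=O)O[C@H]1C[C@@]2(C)[C@@H](CCC(=C)[C@@H]2CC/C(C)=C\C(=O)OC(C)=O)C(C)(C)C1 | intermediate
41 | (13Z)-2β-acetoxylabda-8(17),13-dien-15-oic acid, (2R,5S,9S,10S) | C=C1CC[C@H]2C(C)(C)C[C@@H](OC(C)=O)C[C@]2(C)[C@H]1CC/C(C)=C\C(=O)O | target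

## Step count and risks

Total step count: 24. Longest linear sequence: 23 steps (step 1, then steps 3–24, from dimedone; step 2 is the only side branch).

Steps most likely to fail:

Step 4. The ring closure may leak to the wrong regiochemistry: the dienol can also close a six-membered ring through its α-carbon C1, or the reaction may stall at the aldol stage and give mixtures. The fallback sets out from 9 and uses a pre-formed, regiodefined nucleophile. Soft enolisation (TBSOTf, Et3N, CH2Cl2, 0 °C → rt) should give the linear, thermodynamic TBS dienol ether F1. TiCl4 in CH2Cl2 at −78 °C then activates the dioxolane for an intramolecular vinylogous Mukaiyama addition, which is γ-selective for silyl dienol ethers, to give the C6 2-hydroxyethyl ether F2. Vinylogous E1cB elimination (DBU, toluene, 80 °C) expels the hydroxyethoxy group and returns to the route at 12.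

Step 7. Zinc iodide may ionise the doubly allylic alkoxide or the vinylcyclopropyl carbinol product, with elimination or cyclopropylcarbinyl rearrangement, or a second methylene may be transferred to C5=C6. The fallback sets out from 14 and hands over C20 by a sigmatropic shift instead of a carbenoid. O-Alkylation (KH, Bu3SnCH2I, THF) gives the tributylstannylmethyl ether F3. Tin–lithium exchange (n-BuLi, THF, −78 °C) gives the lithiomethyl ether F4, which is not isolated and undergoes the suprafacial Still–Wittig [2,3]-rearrangement; this places CH2OH on C10 from the β-face and moves the alkene to C1=C2, giving the 10β-hydroxymethyl diene F5. Dess–Martin oxidation gives the aldehyde F6. Huang–Minlon Wolff–Kishner reduction (N2H4·H2O, KOH, diethylene glycol, 200 °C) proceeds through the hydrazone F7 to the 10β-methyl diene F8. Hydroboration with 9-BBN, selective for the disubstituted C1=C2 with boron at C2 away from the quaternary C10, followed by NaOH/H2O2 gives the C2 alcohol F9 as an epimer mixture. Dess–Martin oxidation returns to the route at 19.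

Step 9. The ketyl may fragment in the wrong direction: cleavage of the ring bond C1–C10, assisted by the adjacent C5=C6, would expand ring A, and over-reduction of the ketone is also possible. The fallback sets out from 16 and removes the alkene before the cyclopropane is opened. Hydrogenation over rhodium (H2, 5 % Rh/Al2O3, EtOAc), a metal that spares vinylcyclopropanes, should add hydrogen anti to the β-cyclopropane and give the saturated cyclopropyl carbinol F10 (5α-H). Dess–Martin oxidation gives the saturated cyclopropyl ketone F11. Li/NH3 then opens the unperturbed cyclopropyl ketone at C1–C20 and returns to the route at 20, so step 10 is not needed.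

Further compounds
F1 | step 4 | TBS dienol ether of 9 (O–C2=C1–C10=C5) | CC(C)(C)[Si](C)(C)OC1=CC(C2(CCC3OCCO3)SCCCS2)=CC(C)(C)C1
F2 | step 4 | C6 2-hydroxyethyl ether of aldol adduct 11 (diastereomer mixture) | O=C1C=C2C(C(OCCO)CCC23SCCCS3)C(C)(C)C1
F3 | step 7 | tributylstannylmethyl ether of 14 | CCCC[Sn](CCCC)(CCCC)CO[C@H]1C=C2C(=CCCC23OCCO3)C(C)(C)C1
F4 | step 7 | lithiomethyl ether of 14 (not isolated) | [Li]CO[C@H]1C=C2C(=CCCC23OCCO3)C(C)(C)C1
F5 | step 7 | 10β-hydroxymethyl diene (C1=C2, C5=C6, C9 dioxolane) | OC[C@]12C=CCC(C)(C)C1=CCCC23OCCO3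
F6 | step 7 | 10β-formyl diene | O=C[C@]12C=CCC(C)(C)C1=CCCC23OCCO3
F7 | step 7 | hydrazone of F6 (not isolated) | NN=C[C@]12C=CCC(C)(C)C1=CCCC23OCCO3
F8 | step 7 | 10β-methyl diene (C1=C2, C5=C6, C9 dioxolane) | C[C@]12C=CCC(C)(C)C1=CCCC23OCCO3
F9 | step 7 | C2 alcohol of the 10β-methyl Δ5 series (C2 epimer mixture) | OC1C[C@@]2(C)C(=CCCC23OCCO3)C(C)(C)C1
F10 | step 9 | saturated cyclopropyl carbinol (2β-OH, β-cyclopropane, 5α-H, C9 dioxolane) | O[C@H]1[C@H]2C[C@@]23[C@@H](CCCC34OCCO4)C(C)(C)C1
F11 | step 9 | saturated cyclopropyl ketone (C2 ketone, β-cyclopropane, 5α-H, C9 dioxolane) | O=C1[C@H]2C[C@@]23[C@@H](CCCC34OCCO4)C(C)(C)C1
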